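**Retrosynthetic overview**

1. The last C–C bond is C8–C9, made by Suzuki coupling of lactone alkenyl boronate 28 with bromo-diol 15; one fluoride step then frees the acid and the third hydroxyl.
2. 15 comes from a butanone core: syn reductive aldol of but-3-en-2-one onto trienal 8 (sets C14, C15), then a methyl-ketone boron aldol with bromo enal 3 and in-flask 1,3-syn reduction (sets C11, C13).
3. 8 comes from 2-methyloxazole-4-carbaldehyde by aldol condensation with propanal, boryl olefination and Suzuki coupling with 3.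
4. 28 comes from δ-lactone 24, made in one step by the key ring expansion: the C=O of aldehyde 23 is inserted into the acyl–carbon bond of prochiral 3-allylcyclobutanone 20 (sets C3 and C5); cross-metathesis, oxidation and boryl olefination follow.
5. Ring order: the oxazole is bought; the cyclobutanone ring is formed in step 8 by a (2+2) addition and expanded to the six-membered lactone in step 11.

Numbering used below: C1 is the lactone carbonyl, C3 carries the butenoic acid chain, C5 is the lactone C–O carbon, C6 the adjacent methyl-bearing carbon, then along the chain to C21 (the CH on the oxazole). Target: 3R,5R,6R,11R,13S,14S,15R, all alkenes E.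

Assumption: the facial sense of the two isopinocampheylboron aldols (steps 5 and 7) is assigned from the usual models and was not checked against a primary source; if either runs the other way, the antipodal pinene-derived borane is used and nothing else changes.

**Route**

Step 1
Reactants: 1 methacrolein
Product: 3 (E)-3-bromo-2-methylprop-2-enal, via dibromide 2 (not isolated)
Conditions: Br2 (1.0 equiv), CH2Cl2, −78 to 0 °C; then Et3N (1.2 equiv), 0 to 25 °C
Reagents that add atoms: bromine BrBr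
Why: Alkene bromination followed by dehydrobromination; the α-carbon has no hydrogen, so only the 3-bromo enal can form, and the E isomer (Br trans to CHO) is the thermodynamic product.

Step 2
Reactants: 4 2-methyl-1,3-oxazole-4-carbaldehyde; 5 propanal
Product: 6 (E)-2-methyl-3-(2-methyl-1,3-oxazol-4-yl)prop-2-enal
Conditions: 5 (1.5 equiv, slow addition), NaOH (0.2 equiv), MeOH/H2O, 0 to 25 °C
Reagents that add atoms: none
Why: Crossed aldol condensation (Claisen–Schmidt type) of a non-enolisable heteroaryl aldehyde with propanal; dehydration under equilibrating conditions gives the E trisubstituted enal (C20=C21).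

Step 3
Reactants: 6 (E)-2-methyl-3-(2-methyl-1,3-oxazol-4-yl)prop-2-enal
Product: 7 2-methyl-4-[(1E,3E)-2-methyl-4-(4,4,5,5-tetramethyl-1,3,2-dioxaborolan-2-yl)buta-1,3-dien-1-yl]-1,3-oxazole
Conditions: CrCl2 (8 equiv), Cl2CHBpin (2 equiv), LiI (4 equiv), THF, 25 °C
Reagents that add atoms: 2-(dichloromethyl)-4,4,5,5-tetramethyl-1,3,2-dioxaborolane ClC(Cl)B1OC(C)(C)C(C)(C)O1
Why: Takai–Utimoto boryl olefination; the gem-dichromium carbenoid adds to the aldehyde and anti elimination gives the E alkenyl boronate (C18=C19) without touching the existing alkene.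

Step 4
Reactants: 7 dienyl boronate; 3 (E)-3-bromo-2-methylprop-2-enal
Product: 8 (2E,4E,6E)-2,6-dimethyl-7-(2-methyl-1,3-oxazol-4-yl)hepta-2,4,6-trienal
Conditions: Pd(dppf)Cl2 (5 mol%), K3PO4 (3 equiv), THF/H2O, 25 °C
Reagents that add atoms: none
Why: Suzuki–Miyaura coupling of an alkenyl boronate with a β-bromo enal goes with retention at both alkenes and gives the all-E trienal.

Step 5
Reactants: 9 but-3-en-2-one; 8 trienal
Product: 11 (3R,4R,5E,7E,9E)-4-hydroxy-3,5,9-trimethyl-10-(2-methyl-1,3-oxazol-4-yl)deca-5,7,9-trien-2-one, via boron enolate 10 (not isolated)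
Conditions: (+)-Ipc2BH (from (−)-α-pinene, 1.2 equiv), 9 (1.2 equiv), Et2O, 0 °C, 2 h; then 8, −78 to −40 °C; then pH 7 buffer, MeOH, H2O2, 0 °C
Reagents that add atoms: none
Why: Borane-mediated reductive aldol: 1,4-hydroboration of the s-cis enone gives only the (Z)-enol borinate on the ethyl side of butanone, its Zimmerman–Traxler chair gives the syn aldol, and the isopinocampheyl groups direct attack to the Re face of the enal (C14 R and C15 R in target numbering).

Step 6
Reactants: 11 β-hydroxy ketone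
Product: 12 (3R,4R,5E,7E,9E)-3,5,9-trimethyl-10-(2-methyl-1,3-oxazol-4-yl)-4-(triethylsilyloxy)deca-5,7,9-trien-2-one
Conditions: TESCl (1.3 equiv), imidazole (2 equiv), DMF, 0 °C
Reagents that add atoms: chlorotriethylsilane CC[Si](Cl)(CC)CC
Why: Silyl ether formation blocks retro-aldol and keeps this oxygen from directing the later ketone reduction.

Step 7
Reactants: 12 silyloxy methyl ketone; 3 (E)-3-bromo-2-methylprop-2-enal
Product: 15 (1E,3R,5S,6S,7R,8E,10E,12E)-1-bromo-2,6,8,12-tetramethyl-13-(2-methyl-1,3-oxazol-4-yl)-7-(triethylsilyloxy)trideca-1,8,10,12-tetraene-3,5-diol, via boron enolate 13 (not isolated), via boron aldolate 14 (not isolated)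
Conditions: (−)-Ipc2BCl (from (+)-α-pinene, 1.5 equiv), Et3N (2 equiv), Et2O, 0 °C; then 3 (2 equiv), −78 to −20 °C; then LiBH4 (3 equiv), −78 °C; then pH 7 buffer, MeOH, H2O2, 0 °C
Reagents that add atoms: none
Why: Paterson methyl-ketone boron aldol with in-flask syn reduction: kinetic enolisation on the methyl side and reagent-controlled Re-face attack on the bromo enal set C11 (R), and external hydride attack on the six-membered boron aldolate chelate gives the 11,13-syn diol (C13 S).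

Step 8
Reactants: 16 N,N-dimethylacetamide; 17 penta-1,4-diene
Product: 20 3-(prop-2-en-1-yl)cyclobutan-1-one, via keteniminium triflate 18 (not isolated), via cyclobutaniminium triflate 19 (not isolated)
Conditions: Tf2O (1.1 equiv), 2,4,6-collidine (1.2 equiv), 17 (4 equiv), ClCH2CH2Cl, sealed tube, 80 °C; then aq. NaHCO3, 25 °C
Reagents that add atoms: water O
Why: Ghosez keteniminium (2+2) cycloaddition; the electrophilic keteniminium carbon bonds to the terminal alkene carbon, so the allyl group sits at C3 of the ring, and iminium hydrolysis gives the prochiral ketone (excess diene suppresses double addition).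

Step 9
Reactants: 21 methyl (R)-3-hydroxy-2-methylpropanoate
Product: 22 methyl (R)-2-methyl-3-(triethylsilyloxy)propanoate
Conditions: TESCl (1.1 equiv), imidazole (1.5 equiv), CH2Cl2, 0 to 25 °C
Reagents that add atoms: chlorotriethylsilane CC[Si](Cl)(CC)CC
Why: Standard silylation of the primary alcohol; the stereocentre (later C6) comes from the chiral pool and is not touched.

Step 10
Reactants: 22 silyl ether ester
Product: 23 (R)-2-methyl-3-(triethylsilyloxy)propanal
Conditions: i-Bu2AlH (1.05 equiv), CH2Cl2, −78 °C; aq. KNaC4H4O6 work-up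
Reagents that add atoms: none
Why: Partial ester reduction stops at the aldehyde because the aluminium hemiacetal is stable at −78 °C; the α-stereocentre survives these non-basic conditions and the aldehyde is used at once.

Step 11
Reactants: 20 3-(prop-2-en-1-yl)cyclobutan-1-one; 23 (R)-2-methyl-3-(triethylsilyloxy)propanal
Product: 24 (4R,6R)-4-(prop-2-en-1-yl)-6-[(2R)-1-(triethylsilyloxy)propan-2-yl]oxan-2-one
Conditions: Ni(cod)2 (10 mol%), preformed (4R,5R)-4,5-diphenyl-1,3-bis(2-isopropylphenyl)imidazolin-2-ylidene (12 mol%), 20 (2 equiv), toluene, 40 °C, 23 added over 8 h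
Reagents that add atoms: none
Why: Proposed new method: zerovalent nickel with a bulky chiral carbene should join the η2-bound aldehyde and the strained ketone by hetero-oxidative cyclisation (aldehyde oxygen to ketone carbon, nickel on the Felkin face of the aldehyde carbon so that O5 and the C6 methyl end up syn), strain-driven β-carbon elimination then opens one of the two enantiotopic ring bonds (ligand-controlled, sets C3; the ligand antipode is chosen by screening), and C(sp3)–C(sp3) reductive elimination from the seven-membered nickelacycle closes the δ-lactone with both ring substituents equatorial (cis), a two-atom ring expansion by formal insertion of C=O into the acyl–carbon bond; the closest known reaction types are nickel-catalysed intermolecular alkyne insertion into cyclobutanones, rhodium-catalysed intramolecular carbonyl carboacylation of cyclobutanones and the nickel–carbene Tishchenko coupling of aldehydes through the same kind of dioxanickelacycle.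

Step 12
Reactants: 24 allyl lactone; 25 2-(trimethylsilyl)ethyl prop-2-enoate
Product: 26 2-(trimethylsilyl)ethyl (2E)-4-[(4R,6R)-2-oxo-6-[(2R)-1-(triethylsilyloxy)propan-2-yl]oxan-4-yl]but-2-enoate
Conditions: second-generation Hoveyda–Grubbs catalyst RuCl2(H2IMes)(=CH-C6H4-2-Oi-Pr) (5 mol%), 25 (3 equiv), CH2Cl2, 40 °C
Reagents that add atoms: none
Why: Olefin cross-metathesis of the only alkene in 24 (an unhindered allyl group) with an acrylate, which does not homodimerise, gives the E enoate.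

Step 13
Reactants: 26 silyl ether enoate
Product: 27 2-(trimethylsilyl)ethyl (2E)-4-[(4R,6R)-2-oxo-6-[(2S)-1-oxopropan-2-yl]oxan-4-yl]but-2-enoate
Conditions: (COCl)2 (4 equiv), DMSO (8 equiv), CH2Cl2, −78 to −30 °C; then Et3N, −78 to 0 °C
Reagents that add atoms: none
Why: Swern oxidation applied directly to a primary triethylsilyl ether; the chlorosulfonium salt cleaves the Si–O bond and oxidises the carbon in one operation, the esters are inert, and the sensitive β-acyloxy aldehyde is used crude (C6 unchanged in space; the descriptor changes only through priorities).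

Step 14
Reactants: 27 lactone aldehyde
Product: 28 2-(trimethylsilyl)ethyl (2E)-4-[(4R,6R)-2-oxo-6-[(2R,3E)-4-(4,4,5,5-tetramethyl-1,3,2-dioxaborolan-2-yl)but-3-en-2-yl]oxan-4-yl]but-2-enoate
Conditions: CrCl2 (8 equiv), Cl2CHBpin (2 equiv), LiI (4 equiv), THF, 25 °C
Reagents that add atoms: 2-(dichloromethyl)-4,4,5,5-tetramethyl-1,3,2-dioxaborolane ClC(Cl)B1OC(C)(C)C(C)(C)O1
Why: Takai–Utimoto boryl olefination under non-basic chromium conditions gives the E alkenyl boronate (C7=C8) without epimerising C6 or eliminating the β-acyloxy group.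

Step 15
Reactants: 28 lactone alkenyl boronate; 15 bromo-diol
Product: 29 2-(trimethylsilyl)ethyl (2E)-4-[(4R,6R)-6-[(2R,3E,5E,7R,9S,10S,11R,12E,14E,16E)-7,9-dihydroxy-6,10,12,16-tetramethyl-17-(2-methyl-1,3-oxazol-4-yl)-11-(triethylsilyloxy)heptadeca-3,5,12,14,16-pentaen-2-yl]-2-oxooxan-4-yl]but-2-enoate
Conditions: Pd(PPh3)4 (10 mol%), TlOEt (1.8 equiv), THF/H2O 3:1, 25 °C
Reagents that add atoms: none
Why: Suzuki–Miyaura coupling with a fast mild base joins C8 and C9 with retention of both alkene geometries at room temperature and tolerates the lactone, the free diol and the triene.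

Step 16
Reactants: 29 protected seco-product
Product: 30 (2E)-4-[(4R,6R)-2-oxo-6-[(2R,3E,5E,7R,9S,10S,11R,12E,14E,16E)-7,9,11-trihydroxy-6,10,12,16-tetramethyl-17-(2-methyl-1,3-oxazol-4-yl)heptadeca-3,5,12,14,16-pentaen-2-yl]oxan-4-yl]but-2-enoic acid
Conditions: Bu4NF (5 equiv), THF, 0 to 25 °C; aq. NH4Cl work-up
Reagents that add atoms: none
Why: Fluoride-mediated global deprotection removes the triethylsilyl ether and fragments the 2-(trimethylsilyl)ethyl ester (loss of ethylene) in one acid-free operation that leaves the allylic alcohols, the lactone and the polyenes intact.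

**Compound list**

1 | methacrolein (2-methylprop-2-enal) | C=C(C)C=O | starting material
2 | 2,3-dibromo-2-methylpropanal (racemic) | O=CC(C)(Br)CBr | intermediate
3 | (E)-3-bromo-2-methylprop-2-enal | O=C/C(C)=C/Br | intermediate
4 | 2-methyl-1,3-oxazole-4-carbaldehyde | Cc1nc(C=O)co1 | starting material
5 | propanal | CCC=O | starting material
6 | (E)-2-methyl-3-(2-methyl-1,3-oxazol-4-yl)prop-2-enal | O=C/C(C)=C/c1coc(C)n1 | intermediate
7 | 2-methyl-4-[(1E,3E)-2-methyl-4-(4,4,5,5-tetramethyl-1,3,2-dioxaborolan-2-yl)buta-1,3-dien-1-yl]-1,3-oxazole | CC(/C=C/B1OC(C)(C)C(C)(C)O1)=C\c1coc(C)n1 | intermediate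
8 | (2E,4E,6E)-2,6-dimethyl-7-(2-methyl-1,3-oxazol-4-yl)hepta-2,4,6-trienal | CC(/C=C/C=C(\C)C=O)=C\c1coc(C)n1 | intermediate
9 | but-3-en-2-one | C=CC(C)=O | starting material
10 | (Z)-but-2-en-2-yl bis[(+)-isopinocampheyl]borinate | C/C=C(/C)OB([C@@H]1[C@@H](C)[C@@H]2C[C@H](C1)C2(C)C)[C@@H]1[C@@H](C)[C@@H]2C[C@H](C1)C2(C)C | intermediate
11 | (3R,4R,5E,7E,9E)-4-hydroxy-3,5,9-trimethyl-10-(2-methyl-1,3-oxazol-4-yl)deca-5,7,9-trien-2-one | CC(/C=C/C=C(\C)[C@H](O)[C@@H](C)C(C)=O)=C\c1coc(C)n1 | intermediate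
12 | (3R,4R,5E,7E,9E)-3,5,9-trimethyl-10-(2-methyl-1,3-oxazol-4-yl)-4-(triethylsilyloxy)deca-5,7,9-trien-2-one | CC(/C=C/C=C(\C)[C@H](O[Si](CC)(CC)CC)[C@@H](C)C(C)=O)=C\c1coc(C)n1 | intermediate
13 | bis[(−)-isopinocampheyl]boron enolate of 12 (enol borinate at C12=C13) | CC(/C=C/C=C(\C)[C@H](O[Si](CC)(CC)CC)[C@@H](C)C(=C)OB([C@H]1[C@H](C)[C@H]2C[C@@H](C1)C2(C)C)[C@H]1[C@H](C)[C@H]2C[C@@H](C1)C2(C)C)=C\c1coc(C)n1 | intermediate
14 | bis[(−)-isopinocampheyl]boron aldolate (11R alkoxide, C13 ketone) | CC(/C=C/C=C(\C)[C@H](O[Si](CC)(CC)CC)[C@@H](C)C(=O)C[C@@H](OB([C@H]1[C@H](C)[C@H]2C[C@@H](C1)C2(C)C)[C@H]1[C@H](C)[C@H]2C[C@@H](C1)C2(C)C)/C(C)=C/Br)=C\c1coc(C)n1 | intermediate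
15 | (1E,3R,5S,6S,7R,8E,10E,12E)-1-bromo-2,6,8,12-tetramethyl-13-(2-methyl-1,3-oxazol-4-yl)-7-(triethylsilyloxy)trideca-1,8,10,12-tetraene-3,5-diol | CC(/C=C/C=C(\C)[C@H](O[Si](CC)(CC)CC)[C@@H](C)[C@@H](O)C[C@@H](O)/C(C)=C/Br)=C\c1coc(C)n1 | intermediate
16 | N,N-dimethylacetamide | CC(=O)N(C)C | starting material
17 | penta-1,4-diene | C=CCC=C | starting material
18 | N,N-dimethylketeniminium triflate | C=C=[N+](C)C.[O-]S(=O)(=O)C(F)(F)F | intermediate
19 | N,N-dimethyl-3-(prop-2-en-1-yl)cyclobutan-1-iminium triflate | C=CCC1CC(=[N+](C)C)C1.[O-]S(=O)(=O)C(F)(F)F | intermediate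
20 | 3-(prop-2-en-1-yl)cyclobutan-1-one | C=CCC1CC(=O)C1 | intermediate
21 | methyl (R)-3-hydroxy-2-methylpropanoate | OC[C@@H](C)C(=O)OC | starting material
22 | methyl (R)-2-methyl-3-(triethylsilyloxy)propanoate | CC[Si](CC)(CC)OC[C@@H](C)C(=O)OC | intermediate
23 | (R)-2-methyl-3-(triethylsilyloxy)propanal | CC[Si](CC)(CC)OC[C@@H](C)C=O | intermediate
24 | (4R,6R)-4-(prop-2-en-1-yl)-6-[(2R)-1-(triethylsilyloxy)propan-2-yl]oxan-2-one | CC[Si](CC)(CC)OC[C@@H](C)[C@H]1C[C@@H](CC=C)CC(=O)O1 | intermediate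
25 | 2-(trimethylsilyl)ethyl prop-2-enoate (acrylic acid bought as its silylethyl ester) | C=CC(=O)OCC[Si](C)(C)C | starting material
26 | 2-(trimethylsilyl)ethyl (2E)-4-[(4R,6R)-2-oxo-6-[(2R)-1-(triethylsilyloxy)propan-2-yl]oxan-4-yl]but-2-enoate | CC[Si](CC)(CC)OC[C@@H](C)[C@H]1C[C@@H](C/C=C/C(=O)OCC[Si](C)(C)C)CC(=O)O1 | intermediate
27 | 2-(trimethylsilyl)ethyl (2E)-4-[(4R,6R)-2-oxo-6-[(2S)-1-oxopropan-2-yl]oxan-4-yl]but-2-enoate | O=C[C@@H](C)[C@H]1C[C@@H](C/C=C/C(=O)OCC[Si](C)(C)C)CC(=O)O1 | intermediate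
28 | 2-(trimethylsilyl)ethyl (2E)-4-[(4R,6R)-2-oxo-6-[(2R,3E)-4-(4,4,5,5-tetramethyl-1,3,2-dioxaborolan-2-yl)but-3-en-2-yl]oxan-4-yl]but-2-enoate | CC1(C)OB(/C=C/[C@@H](C)[C@H]2C[C@@H](C/C=C/C(=O)OCC[Si](C)(C)C)CC(=O)O2)OC1(C)C | intermediate
29 | 2-(trimethylsilyl)ethyl ester of 30 carrying a triethylsilyl ether on O15 (all stereocentres as in 30) | CC(/C=C/C=C(\C)[C@H](O[Si](CC)(CC)CC)[C@@H](C)[C@@H](O)C[C@@H](O)/C(C)=C/C=C/[C@@H](C)[C@H]1C[C@@H](C/C=C/C(=O)OCC[Si](C)(C)C)CC(=O)O1)=C\c1coc(C)n1 | intermediate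
30 | (2E)-4-[(4R,6R)-2-oxo-6-[(2R,3E,5E,7R,9S,10S,11R,12E,14E,16E)-7,9,11-trihydroxy-6,10,12,16-tetramethyl-17-(2-methyl-1,3-oxazol-4-yl)heptadeca-3,5,12,14,16-pentaen-2-yl]oxan-4-yl]but-2-enoic acid (CNP0198746.1) | CC(/C=C/C=C(\C)[C@H](O)[C@@H](C)[C@@H](O)C[C@@H](O)/C(C)=C/C=C/[C@@H](C)[C@H]1C[C@@H](C/C=C/C(=O)O)CC(=O)O1)=C\c1coc(C)n1 | target

**Totals and risks**

Total steps: 16. Longest linear sequence: 8 (steps 9–16; the oxazole branch, steps 2–7 then 15–16, is also 8).

Most likely to fail, first: step 11, the proposed ring expansion. Aldehyde homo-Tishchenko coupling, β-hydride elimination from the dialkylnickel intermediate or poor facial control could defeat it. The fallback uses known chemistry, sets out from aldehyde 23 and returns at lactone 24. A BF3·OEt2-promoted Mukaiyama aldol of 23 with the bis(trimethylsilyl) dienol ether of methyl acetoacetate gives, under Felkin control, methyl (5R,6R)-5-hydroxy-6-methyl-3-oxo-7-(triethylsilyloxy)heptanoate F1. K2CO3 in MeOH closes it to (6R)-6-[(2R)-1-(triethylsilyloxy)propan-2-yl]oxane-2,4-dione F2. Tf2O and Et3N give the enol triflate (2R)-6-oxo-2-[(2R)-1-(triethylsilyloxy)propan-2-yl]-3,6-dihydro-2H-pyran-4-yl trifluoromethanesulfonate F3. Stille coupling with Bu3Sn(CH2CH=CH2) and Pd(PPh3)4 gives (6R)-4-(prop-2-en-1-yl)-6-[(2R)-1-(triethylsilyloxy)propan-2-yl]-5,6-dihydro-2H-pyran-2-one F4. Conjugate reduction with [(Ph3P)CuH]6 delivers hydride trans to the C6 substituent and gives the cis lactone 24.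

Second: step 7. Reagent control in methyl-ketone Ipc2B aldols is moderate and the α-methyl β-silyloxy ketone may oppose it, so the C11 ratio could be low. The fallback replaces reagent control with substrate-controlled 1,5-anti induction; it sets out from hydroxy ketone 11 and returns at target 30. 11 is converted under acid-free conditions (2-(4-methoxybenzyloxy)-4-methylquinoline, MeOTf, MgO) into (3R,4R,5E,7E,9E)-4-[(4-methoxyphenyl)methoxy]-3,5,9-trimethyl-10-(2-methyl-1,3-oxazol-4-yl)deca-5,7,9-trien-2-one F5. Its Bu2BOTf/i-Pr2NEt enolate adds to 3 with 1,5-anti induction from the β-benzyloxy group, and LiBH4 in the same flask gives (1E,3R,5S,6S,7R,8E,10E,12E)-1-bromo-7-[(4-methoxyphenyl)methoxy]-2,6,8,12-tetramethyl-13-(2-methyl-1,3-oxazol-4-yl)trideca-1,8,10,12-tetraene-3,5-diol F6. Suzuki coupling with 28 as in step 15 gives the 2-(trimethylsilyl)ethyl ester of 30 carrying a 4-methoxybenzyl ether on O15 F7. DDQ in pH 7 buffered CH2Cl2 gives the 2-(trimethylsilyl)ethyl ester of 30 F8, and Bu4NF as in step 16 gives 30.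

Third: step 5. The enantioselectivity of the Ipc2B (Z)-enolate generated by 1,4-hydroboration is less documented for a simple vinyl ketone than for acrylamides, and the trienal is a weak electrophile. The fallback is an auxiliary-controlled aldol; it sets out from trienal 8 and returns at ketone 12. Propanoyl chloride acylates lithiated (R)-4-benzyl-1,3-oxazolidin-2-one to give (4R)-4-benzyl-3-propanoyl-1,3-oxazolidin-2-one F9. Its Bu2BOTf/i-Pr2NEt enolate gives with 8 the Evans syn adduct (4R)-4-benzyl-3-[(2R,3R,4E,6E,8E)-3-hydroxy-2,4,8-trimethyl-9-(2-methyl-1,3-oxazol-4-yl)nona-4,6,8-trienoyl]-1,3-oxazolidin-2-one F10. AlMe3 and MeONHMe·HCl give (2R,3R,4E,6E,8E)-3-hydroxy-N-methoxy-N,2,4,8-tetramethyl-9-(2-methyl-1,3-oxazol-4-yl)nona-4,6,8-trienamide F11. TESCl and imidazole give its 3-O-triethylsilyl ether F12, and MeMgBr gives 12.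

**Further compounds**

F1 | step 11 | methyl (5R,6R)-5-hydroxy-6-methyl-3-oxo-7-(triethylsilyloxy)heptanoate | CC[Si](CC)(CC)OC[C@@H](C)[C@H](O)CC(=O)CC(=O)OC
F2 | step 11 | (6R)-6-[(2R)-1-(triethylsilyloxy)propan-2-yl]oxane-2,4-dione | CC[Si](CC)(CC)OC[C@@H](C)[C@H]1CC(=O)CC(=O)O1
F3 | step 11 | (2R)-6-oxo-2-[(2R)-1-(triethylsilyloxy)propan-2-yl]-3,6-dihydro-2H-pyran-4-yl trifluoromethanesulfonate | CC[Si](CC)(CC)OC[C@@H](C)[C@H]1CC(OS(=O)(=O)C(F)(F)F)=CC(=O)O1
F4 | step 11 | (6R)-4-(prop-2-en-1-yl)-6-[(2R)-1-(triethylsilyloxy)propan-2-yl]-5,6-dihydro-2H-pyran-2-one | CC[Si](CC)(CC)OC[C@@H](C)[C@H]1CC(CC=C)=CC(=O)O1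
F5 | step 7 | (3R,4R,5E,7E,9E)-4-[(4-methoxyphenyl)methoxy]-3,5,9-trimethyl-10-(2-methyl-1,3-oxazol-4-yl)deca-5,7,9-trien-2-one | CC(/C=C/C=C(\C)[C@H](OCc2ccc(OC)cc2)[C@@H](C)C(C)=O)=C\c1coc(C)n1
F6 | step 7 | (1E,3R,5S,6S,7R,8E,10E,12E)-1-bromo-7-[(4-methoxyphenyl)methoxy]-2,6,8,12-tetramethyl-13-(2-methyl-1,3-oxazol-4-yl)trideca-1,8,10,12-tetraene-3,5-diol | CC(/C=C/C=C(\C)[C@H](OCc2ccc(OC)cc2)[C@@H](C)[C@@H](O)C[C@@H](O)/C(C)=C/Br)=C\c1coc(C)n1
F7 | step 7 | 2-(trimethylsilyl)ethyl ester of 30 carrying a 4-methoxybenzyl ether on O15 | CC(/C=C/C=C(\C)[C@H](OCc2ccc(OC)cc2)[C@@H](C)[C@@H](O)C[C@@H](O)/C(C)=C/C=C/[C@@H](C)[C@H]2C[C@@H](C/C=C/C(=O)OCC[Si](C)(C)C)CC(=O)O2)=C\c1coc(C)n1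
F8 | step 7 | 2-(trimethylsilyl)ethyl ester of 30 | CC(/C=C/C=C(\C)[C@H](O)[C@@H](C)[C@@H](O)C[C@@H](O)/C(C)=C/C=C/[C@@H](C)[C@H]2C[C@@H](C/C=C/C(=O)OCC[Si](C)(C)C)CC(=O)O2)=C\c1coc(C)n1
F9 | step 5 | (4R)-4-benzyl-3-propanoyl-1,3-oxazolidin-2-one | CCC(=O)N1[C@H](Cc2ccccc2)COC1=O
F10 | step 5 | (4R)-4-benzyl-3-[(2R,3R,4E,6E,8E)-3-hydroxy-2,4,8-trimethyl-9-(2-methyl-1,3-oxazol-4-yl)nona-4,6,8-trienoyl]-1,3-oxazolidin-2-one | CC(/C=C/C=C(\C)[C@H](O)[C@@H](C)C(=O)N2[C@H](Cc3ccccc3)COC2=O)=C\c1coc(C)n1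
F11 | step 5 | (2R,3R,4E,6E,8E)-3-hydroxy-N-methoxy-N,2,4,8-tetramethyl-9-(2-methyl-1,3-oxazol-4-yl)nona-4,6,8-trienamide | CC(/C=C/C=C(\C)[C@H](O)[C@@H](C)C(=O)N(C)OC)=C\c1coc(C)n1
F12 | step 5 | (2R,3R,4E,6E,8E)-N-methoxy-N,2,4,8-tetramethyl-9-(2-methyl-1,3-oxazol-4-yl)-3-(triethylsilyloxy)nona-4,6,8-trienamide | CC(/C=C/C=C(\C)[C@H](O[Si](CC)(CC)CC)[C@@H](C)C(=O)N(C)OC)=C\c1coc(C)n1
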